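**Retrosynthetic overview**

1. Numbering runs from the carboxyl carbon C1 to C17, which carries the 2-methyl-1,3-oxazol-4-yl ring. The enabling feature is the C9(OH)–C10(CH3)–C11(OH) triad, whose C11 carbinol sits on C12 of the C12–C17 triene: C9 can be raised to a ketone, the C10 methyl lowered to a vinyl CH2, and C11 becomes the formyl carbon of a non-enolisable 2-methyl trienal.
2. Key disconnection C10–C11: reductive syn-aldol union of vinyl ketone 19 (C1–C10) with trienal 9 (C11–C17 plus oxazole); the C9 ketone that remains then relays C11 to C9 by a 1,3-anti reduction.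
3. West half: C6/C7 by anti crotylboration, C4=C5 by vinylogous Horner–Wadsworth–Emmons olefination with phosphonate 3, C9–C10 by vinyl Grignard addition and oxidation.
4. East half: C16=C17 by Wittig olefination of 2-methyl-1,3-oxazole-4-carbaldehyde, C14=C15 by the same phosphonate 3, then adjustment to the aldehyde.
5. No ring is formed: the oxazole ring is bought intact; the endgame is desilylation and ester hydrolysis.

Key step: step 14

Remark: the target is taken as (2E,4E,6S,7R,9S,10S,11R,12E,14E,16E); compounds 1, 2, 4, 5 and 10 are assumed to be catalogue compounds, and the facial sense quoted for the isopinocampheyl boron reagents in steps 6 and 14 is the one expected by analogy with the allyl- and crotylboranes of the same pinene series.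

**Route**

Step 1
Reactants: 1 ethyl (2E)-4-bromo-2-methylbut-2-enoate; 2 triethyl phosphite
Product: 3 ethyl (2E)-4-(diethoxyphosphoryl)-2-methylbut-2-enoate
Conditions: neat, 130 °C, EtBr distilled off
Reagents that add atoms: none
Why: Michaelis–Arbuzov reaction, in which SN2 attack of phosphorus on the primary allylic bromide and loss of bromoethane should give the phosphonate with the E trisubstituted double bond untouched and no stereocentre formed.

Step 2
Reactants: 4 2-methyl-1,3-oxazole-4-carbaldehyde; 5 2-(triphenylphosphoranylidene)propanal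
Product: 6 (2E)-2-methyl-3-(2-methyl-1,3-oxazol-4-yl)prop-2-enal
Conditions: toluene, 90 °C
Reagents that add atoms: none
Why: Wittig olefination with a stabilised α-branched formyl ylide, which should give the E trisubstituted enal (oxazole trans to the formyl group) and creates no stereocentre.

Step 3
Reactants: 6 enal; 3 phosphonate
Product: 7 ethyl (2E,4E,6E)-2,6-dimethyl-7-(2-methyl-1,3-oxazol-4-yl)hepta-2,4,6-trienoate
Conditions: LiN(SiMe3)2, THF, −78 °C; then 6, −78 → 0 °C
Reagents that add atoms: none
Why: vinylogous Horner–Wadsworth–Emmons olefination, in which the lithiated allylic phosphonate reacts at the carbon next to phosphorus and should form the new C14=C15 bond E while the 2E geometry of the reagent is kept.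

Step 4
Reactants: 7 trienoate
Product: 8 (2E,4E,6E)-2,6-dimethyl-7-(2-methyl-1,3-oxazol-4-yl)hepta-2,4,6-trien-1-ol
Conditions: iBu2AlH, CH2Cl2, −78 °C; aq. potassium sodium tartrate work-up
Reagents that add atoms: none
Why: hydride reduction of the conjugated ester with iBu2AlH proceeds by 1,2-addition to the allylic alcohol and should leave the triene and the oxazole untouched.

Step 5
Reactants: 8 trienol
Product: 9 (2E,4E,6E)-2,6-dimethyl-7-(2-methyl-1,3-oxazol-4-yl)hepta-2,4,6-trienal
Conditions: MnO2, CH2Cl2, rt, dark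
Reagents that add atoms: none
Why: allylic oxidation with MnO2 is selective for the trienylic primary alcohol and should stop at the aldehyde without changing the double-bond geometry.

Step 6
Reactants: 10 3-[(4-methoxyphenyl)methoxy]propanal
Product: 12 (3R,4S)-1-[(4-methoxyphenyl)methoxy]-4-methylhex-5-en-3-ol, via boron alkoxide 11 (not isolated)
Conditions: trans-2-butene, KOtBu, n-BuLi, THF, −78 → −45 °C; (−)-Ipc2BOMe [from (+)-α-pinene], −78 °C; BF3·OEt2; then 10, −78 °C; NaOH, H2O2, 0 °C → rt
Reagents that add atoms: trans-2-butene, C/C=C/C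
Why: Brown crotylboration, in which the (E)-crotylborane adds through a closed six-membered chair so that the E geometry gives the anti relationship and the isopinocampheyl groups from (+)-α-pinene should direct attack to the Si face of the aldehyde, setting C7 as R and C6 as S (target numbering).

Step 7
Reactants: 12 homoallylic alcohol
Product: 13 tert-butyl{[(3R,4S)-1-[(4-methoxyphenyl)methoxy]-4-methylhex-5-en-3-yl]oxy}dimethylsilane
Conditions: TBSOTf, 2,6-lutidine, CH2Cl2, −78 → 0 °C
Reagents that add atoms: tert-butyldimethylsilyl trifluoromethanesulfonate (TBSOTf), CC(C)(C)[Si](C)(C)OS(=O)(=O)C(F)(F)F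
Why: silylation of the secondary alcohol with the silyl triflate and a hindered pyridine base should be fast at low temperature and leave the PMB ether, the alkene and both stereocentres untouched.

Step 8
Reactants: 13 silyl ether
Product: 14 (2R,3R)-3-[(tert-butyldimethylsilyl)oxy]-5-[(4-methoxyphenyl)methoxy]-2-methylpentanal
Conditions: OsO4 (cat.), NaIO4, 2,6-lutidine, dioxane/H2O, rt
Reagents that add atoms: OsO4, O=[Os](=O)(=O)=O (catalytic oxygen carrier); NaIO4, [Na+].[O-]I(=O)(=O)=O (stoichiometric oxygen source)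
Why: Lemieux–Johnson oxidative cleavage (OsO4-catalysed dihydroxylation, then periodate cleavage), buffered with 2,6-lutidine, should convert the terminal vinyl group into the aldehyde under near-neutral conditions that spare the PMB ether and do not epimerise the α-methyl centre.

Step 9
Reactants: 14 aldehyde; 3 phosphonate
Product: 15 ethyl (2E,4E,6S,7R)-7-[(tert-butyldimethylsilyl)oxy]-9-[(4-methoxyphenyl)methoxy]-2,6-dimethylnona-2,4-dienoate
Conditions: LiN(SiMe3)2, THF, −78 °C; then 14, −78 → 0 °C
Reagents that add atoms: none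
Why: vinylogous Horner–Wadsworth–Emmons olefination with the same weakly basic phosphonate anion, used at low temperature so that the α-stereocentre should survive, installs the (2E,4E)-dienoate with the new C4=C5 bond E.

Step 10
Reactants: 15 PMB ether
Product: 16 ethyl (2E,4E,6S,7R)-7-[(tert-butyldimethylsilyl)oxy]-9-hydroxy-2,6-dimethylnona-2,4-dienoate
Conditions: DDQ, CH2Cl2/pH 7 buffer, 0 °C
Reagents that add atoms: none
Why: oxidative PMB cleavage, in which DDQ abstracts hydride from the electron-rich benzylic position and water hydrolyses the oxocarbenium ion, while the electron-poor dienoate and the silyl ether should be inert.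

Step 11
Reactants: 16 primary alcohol
Product: 17 ethyl (2E,4E,6S,7R)-7-[(tert-butyldimethylsilyl)oxy]-2,6-dimethyl-9-oxonona-2,4-dienoate
Conditions: Dess–Martin periodinane, CH2Cl2, 0 °C → rt
Reagents that add atoms: none
Why: Dess–Martin oxidation should take the primary alcohol to the aldehyde under neutral conditions that neither eliminate the β-silyloxy group nor touch the stereocentres.

Step 12
Reactants: 17 aldehyde
Product: 18 ethyl (2E,4E,6S,7R)-7-[(tert-butyldimethylsilyl)oxy]-9-hydroxy-2,6-dimethylundeca-2,4,10-trienoate (both C9 epimers)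
Conditions: CH2=CHMgBr, THF, −78 °C; aq. NH4Cl
Reagents that add atoms: vinylmagnesium bromide, C=C[Mg]Br
Why: Grignard 1,2-addition, at low temperature chemoselective for the aldehyde over the hindered conjugated ester, should give the allylic alcohol as a mixture of C9 epimers, which is of no consequence because C9 is oxidised in the next step.

Step 13
Reactants: 18 allylic alcohol
Product: 19 ethyl (2E,4E,6S,7R)-7-[(tert-butyldimethylsilyl)oxy]-2,6-dimethyl-9-oxoundeca-2,4,10-trienoate
Conditions: Dess–Martin periodinane, CH2Cl2, 0 °C; used at once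
Reagents that add atoms: none
Why: Dess–Martin oxidation of the secondary allylic alcohol should give the vinyl ketone under neutral conditions that avoid β-elimination of the C7 silyloxy group, and the two C9 epimers converge.

Step 14
Reactants: 19 vinyl ketone; 9 trienal
Product: 22 ethyl (2E,4E,6S,7R,10R,11R,12E,14E,16E)-7-[(tert-butyldimethylsilyl)oxy]-11-hydroxy-2,6,10,12,16-pentamethyl-17-(2-methyl-1,3-oxazol-4-yl)-9-oxoheptadeca-2,4,12,14,16-pentaenoate, via Z-enol borinate 20 (not isolated), via boron aldolate 21 (not isolated)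
Conditions: 19 (1.2 equiv), (+)-Ipc2BH [from (−)-α-pinene, 1.1 equiv], THF, 0 °C; then 9 (1.0 equiv), −78 → −20 °C; pH 7 buffer, MeOH, H2O2, 0 °C
Reagents that add atoms: none
Why: Reductive aldol union: the B–H bond of Ipc2BH adds 1,4 across the s-cis C9(=O)–C10=CH2 unit of 19 through a six-membered transition state, so that the terminal CH2 becomes the C10 methyl group and the Z-enol borinate 20 is formed regiospecifically; 20 then adds to the formyl group of 9 through a closed Zimmerman–Traxler chair to give boron aldolate 21, which the buffered peroxide work-up releases as 22. The closest known reaction types are the conjugate hydroboration–aldol sequence of vinyl ketones with dialkylboranes and the Ipc2B-mediated syn aldol of ethyl ketones with 2-methyl enals. No ring is closed. C10 and C11 are created together: the 10,11-syn relationship follows from the Z enolate in the chair with the trienyl group equatorial, and the absolute sense (attack on the Re face of the aldehyde, 11R and hence 10R in 22) should be controlled by the isopinocampheyl ligands derived from (−)-α-pinene, the silylated C7 oxygen exerting no significant remote bias. The step needs site selectivity of the borane for the enone over the dienoate and regiocontrol of the enolate: the unsubstituted, s-cis-capable vinyl ketone is by far the most reactive acceptor toward the hindered borane, the β-substituted 2-methyl dienoate is not, and the enolate can form only toward C10 and never toward C8. The aldehyde partner has no α-hydrogen and no stereocentre, so neither self-condensation nor a mismatched substrate bias is expected.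

Step 15
Reactants: 22 aldol adduct
Product: 23 ethyl (2E,4E,6S,7R,9S,10S,11R,12E,14E,16E)-7-[(tert-butyldimethylsilyl)oxy]-9,11-dihydroxy-2,6,10,12,16-pentamethyl-17-(2-methyl-1,3-oxazol-4-yl)heptadeca-2,4,12,14,16-pentaenoate
Conditions: Me4NBH(OAc)3, MeCN/AcOH, −30 → −20 °C
Reagents that add atoms: none
Why: Evans–Saksena reduction, in which the C11 hydroxyl exchanges an acetate on boron and the resulting alkoxyborohydride delivers hydride intramolecularly through a chair transition state, should set C9 anti to C11 (9S), the silylated C7 oxygen being unable to direct.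

Step 16
Reactants: 23 diol silyl ether
Product: 24 ethyl (2E,4E,6S,7R,9S,10S,11R,12E,14E,16E)-7,9,11-trihydroxy-2,6,10,12,16-pentamethyl-17-(2-methyl-1,3-oxazol-4-yl)heptadeca-2,4,12,14,16-pentaenoate
Conditions: Bu4NF, AcOH (1:1), THF, 0 °C → rt
Reagents that add atoms: none
Why: fluoride-mediated desilylation, buffered with acetic acid to keep the medium near neutral, should remove the C7 TBS ether without ionising the C11 trienylic alcohol or touching any stereocentre.

Step 17
Reactants: 24 triol ethyl ester
Product: 25 (2E,4E,6S,7R,9S,10S,11R,12E,14E,16E)-7,9,11-trihydroxy-2,6,10,12,16-pentamethyl-17-(2-methyl-1,3-oxazol-4-yl)heptadeca-2,4,12,14,16-pentaenoic acid (CNP0108844.1)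
Conditions: LiOH, THF/MeOH/H2O, 0 °C → rt; then dilute HCl to pH 4–5, 0 °C
Reagents that add atoms: lithium hydroxide, [Li+].[OH-]
Why: saponification of the ethyl dienoate by hydroxide at the acyl carbon, followed by careful acidification, should release the acid without affecting any stereocentre or exposing the trienylic alcohol to strong acid.

**Compound list**

1 | ethyl (2E)-4-bromo-2-methylbut-2-enoate | CCOC(=O)/C(C)=C/CBr | starting material
2 | triethyl phosphite | CCOP(OCC)OCC | starting material
3 | ethyl (2E)-4-(diethoxyphosphoryl)-2-methylbut-2-enoate | CCOC(=O)/C(C)=C/CP(=O)(OCC)OCC | intermediate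
4 | 2-methyl-1,3-oxazole-4-carbaldehyde | Cc1nc(C=O)co1 | starting material
5 | 2-(triphenylphosphoranylidene)propanal | CC(C=O)=P(c1ccccc1)(c1ccccc1)c1ccccc1 | starting material
6 | (2E)-2-methyl-3-(2-methyl-1,3-oxazol-4-yl)prop-2-enal | O=C/C(C)=C/c1coc(C)n1 | intermediate
7 | ethyl (2E,4E,6E)-2,6-dimethyl-7-(2-methyl-1,3-oxazol-4-yl)hepta-2,4,6-trienoate | CCOC(=O)/C(C)=C/C=C/C(C)=C/c1coc(C)n1 | intermediate
8 | (2E,4E,6E)-2,6-dimethyl-7-(2-methyl-1,3-oxazol-4-yl)hepta-2,4,6-trien-1-ol | OC/C(C)=C/C=C/C(C)=C/c1coc(C)n1 | intermediate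
9 | (2E,4E,6E)-2,6-dimethyl-7-(2-methyl-1,3-oxazol-4-yl)hepta-2,4,6-trienal | O=C/C(C)=C/C=C/C(C)=C/c1coc(C)n1 | intermediate
10 | 3-[(4-methoxyphenyl)methoxy]propanal | COc1ccc(COCCC=O)cc1 | starting material
11 | (3R,4S)-1-[(4-methoxyphenyl)methoxy]-4-methylhex-5-en-3-yl diisopinocampheylborinate (Ipc groups from (+)-α-pinene) | COc1ccc(COCC[C@@H](OB([C@@H]2C[C@@H]3C[C@H]([C@H]2C)C3(C)C)[C@@H]2C[C@@H]3C[C@H]([C@H]2C)C3(C)C)[C@@H](C)C=C)cc1 | intermediate
12 | (3R,4S)-1-[(4-methoxyphenyl)methoxy]-4-methylhex-5-en-3-ol | COc1ccc(COCC[C@@H](O)[C@@H](C)C=C)cc1 | intermediate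
13 | tert-butyl{[(3R,4S)-1-[(4-methoxyphenyl)methoxy]-4-methylhex-5-en-3-yl]oxy}dimethylsilane | COc1ccc(COCC[C@@H](O[Si](C)(C)C(C)(C)C)[C@@H](C)C=C)cc1 | intermediate
14 | (2R,3R)-3-[(tert-butyldimethylsilyl)oxy]-5-[(4-methoxyphenyl)methoxy]-2-methylpentanal | COc1ccc(COCC[C@@H](O[Si](C)(C)C(C)(C)C)[C@@H](C)C=O)cc1 | intermediate
15 | ethyl (2E,4E,6S,7R)-7-[(tert-butyldimethylsilyl)oxy]-9-[(4-methoxyphenyl)methoxy]-2,6-dimethylnona-2,4-dienoate | COc1ccc(COCC[C@@H](O[Si](C)(C)C(C)(C)C)[C@@H](C)/C=C/C=C(\C)C(=O)OCC)cc1 | intermediate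
16 | ethyl (2E,4E,6S,7R)-7-[(tert-butyldimethylsilyl)oxy]-9-hydroxy-2,6-dimethylnona-2,4-dienoate | OCC[C@@H](O[Si](C)(C)C(C)(C)C)[C@@H](C)/C=C/C=C(\C)C(=O)OCC | intermediate
17 | ethyl (2E,4E,6S,7R)-7-[(tert-butyldimethylsilyl)oxy]-2,6-dimethyl-9-oxonona-2,4-dienoate | O=CC[C@@H](O[Si](C)(C)C(C)(C)C)[C@@H](C)/C=C/C=C(\C)C(=O)OCC | intermediate
18 | ethyl (2E,4E,6S,7R)-7-[(tert-butyldimethylsilyl)oxy]-9-hydroxy-2,6-dimethylundeca-2,4,10-trienoate (both C9 epimers) | C=CC(O)C[C@@H](O[Si](C)(C)C(C)(C)C)[C@@H](C)/C=C/C=C(\C)C(=O)OCC | intermediate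
19 | ethyl (2E,4E,6S,7R)-7-[(tert-butyldimethylsilyl)oxy]-2,6-dimethyl-9-oxoundeca-2,4,10-trienoate | C=CC(=O)C[C@@H](O[Si](C)(C)C(C)(C)C)[C@@H](C)/C=C/C=C(\C)C(=O)OCC | intermediate
20 | ethyl (2E,4E,6S,7R,9Z)-7-[(tert-butyldimethylsilyl)oxy]-9-[(diisopinocampheylboranyl)oxy]-2,6-dimethylundeca-2,4,9-trienoate (Ipc groups from (−)-α-pinene) | C/C=C(\OB([C@H]1C[C@H]2C[C@@H]([C@@H]1C)C2(C)C)[C@H]1C[C@H]2C[C@@H]([C@@H]1C)C2(C)C)C[C@@H](O[Si](C)(C)C(C)(C)C)[C@@H](C)/C=C/C=C(\C)C(=O)OCC | intermediate
21 | O11-(diisopinocampheylboranyl) derivative of 22 (boron aldolate, Ipc groups from (−)-α-pinene) | CC(/C=C/C=C(\C)[C@H](OB([C@H]1C[C@H]2C[C@@H]([C@@H]1C)C2(C)C)[C@H]1C[C@H]2C[C@@H]([C@@H]1C)C2(C)C)[C@@H](C)C(=O)C[C@@H](O[Si](C)(C)C(C)(C)C)[C@@H](C)/C=C/C=C(\C)C(=O)OCC)=C\c1coc(C)n1 | intermediate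
22 | ethyl (2E,4E,6S,7R,10R,11R,12E,14E,16E)-7-[(tert-butyldimethylsilyl)oxy]-11-hydroxy-2,6,10,12,16-pentamethyl-17-(2-methyl-1,3-oxazol-4-yl)-9-oxoheptadeca-2,4,12,14,16-pentaenoate | CC(/C=C/C=C(\C)[C@H](O)[C@@H](C)C(=O)C[C@@H](O[Si](C)(C)C(C)(C)C)[C@@H](C)/C=C/C=C(\C)C(=O)OCC)=C\c1coc(C)n1 | intermediate
23 | ethyl (2E,4E,6S,7R,9S,10S,11R,12E,14E,16E)-7-[(tert-butyldimethylsilyl)oxy]-9,11-dihydroxy-2,6,10,12,16-pentamethyl-17-(2-methyl-1,3-oxazol-4-yl)heptadeca-2,4,12,14,16-pentaenoate | CC(/C=C/C=C(\C)[C@H](O)[C@@H](C)[C@@H](O)C[C@@H](O[Si](C)(C)C(C)(C)C)[C@@H](C)/C=C/C=C(\C)C(=O)OCC)=C\c1coc(C)n1 | intermediate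
24 | ethyl (2E,4E,6S,7R,9S,10S,11R,12E,14E,16E)-7,9,11-trihydroxy-2,6,10,12,16-pentamethyl-17-(2-methyl-1,3-oxazol-4-yl)heptadeca-2,4,12,14,16-pentaenoate | CC(/C=C/C=C(\C)[C@H](O)[C@@H](C)[C@@H](O)C[C@@H](O)[C@@H](C)/C=C/C=C(\C)C(=O)OCC)=C\c1coc(C)n1 | intermediate
25 | (2E,4E,6S,7R,9S,10S,11R,12E,14E,16E)-7,9,11-trihydroxy-2,6,10,12,16-pentamethyl-17-(2-methyl-1,3-oxazol-4-yl)heptadeca-2,4,12,14,16-pentaenoic acid | CC(/C=C/C=C(\C)[C@H](O)[C@@H](C)[C@@H](O)C[C@@H](O)[C@@H](C)/C=C/C=C(\C)C(=O)O)=C\c1coc(C)n1 | target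

**Step count and risks**

Total step count: 17. Longest linear sequence: 12 steps (steps 6–17, from 10).

Steps most likely to fail:

1. Step 14. The conjugate hydroboration may lose chemoselectivity: 1,2-reduction of the ketone, attack of the borane on the dienoate, or oligomerisation of the vinyl ketone before the enolate is formed. The fallback sets out from 17 and comes back at 22. Addition of EtMgBr to 17 (THF, −78 °C) should give ethyl (2E,4E,6S,7R)-7-[(tert-butyldimethylsilyl)oxy]-9-hydroxy-2,6-dimethylundeca-2,4-dienoate F1 as both C9 epimers. Dess–Martin oxidation should then give the saturated ethyl ketone ethyl (2E,4E,6S,7R)-7-[(tert-butyldimethylsilyl)oxy]-2,6-dimethyl-9-oxoundeca-2,4-dienoate F2. Soft enolisation of F2 with (+)-Ipc2BOTf and i-Pr2NEt (CH2Cl2, −78 °C), expected on the less hindered ethyl side, gives the same enol borinate 20 without any B–H reagent; this is combined with 9 and worked up as in step 14 to give 22.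

2. Step 9. The α-methyl aldehyde 14 may epimerise at C6 under the basic olefination, or the new C4=C5 bond may form with incomplete E selectivity. The fallback sets out from 13 and comes back at 15. Wittig olefination of acrolein with ethyl 2-(triphenylphosphoranylidene)propanoate should give ethyl (2E)-2-methylpenta-2,4-dienoate F3. Cross-metathesis of 13 with an excess of F3 (second-generation Hoveyda–Grubbs catalyst, CH2Cl2, 40 °C) should engage only the terminal vinyl group of F3, the trisubstituted electron-poor double bond being inert, and give 15 directly with no aldehyde at C5 and no base.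

3. Step 15. The C11 trienylic alcohol may ionise in the acetic acid medium, or the 1,3-anti selectivity may be eroded. The fallback sets out from 22 and comes back at 25. Evans–Tishchenko reduction of 22 with acetaldehyde and catalytic SmI2 (THF, −10 °C) delivers hydride from the hemiacetal formed at the C11 oxygen to C9 within a samarium-bound six-membered transition state. Under non-acidic conditions it should give the 9,11-anti diol as its C11 acetate, ethyl (2E,4E,6S,7R,9S,10S,11R,12E,14E,16E)-11-(acetyloxy)-7-[(tert-butyldimethylsilyl)oxy]-9-hydroxy-2,6,10,12,16-pentamethyl-17-(2-methyl-1,3-oxazol-4-yl)heptadeca-2,4,12,14,16-pentaenoate F4. Desilylation as in step 16 should give ethyl (2E,4E,6S,7R,9S,10S,11R,12E,14E,16E)-11-(acetyloxy)-7,9-dihydroxy-2,6,10,12,16-pentamethyl-17-(2-methyl-1,3-oxazol-4-yl)heptadeca-2,4,12,14,16-pentaenoate F5. The saponification of step 17, run with additional LiOH, cleaves the acetate together with the ethyl ester and gives 25; any acetyl migration between O11 and O9 on the way is without consequence.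

Further compounds
F1 | step 14 | ethyl (2E,4E,6S,7R)-7-[(tert-butyldimethylsilyl)oxy]-9-hydroxy-2,6-dimethylundeca-2,4-dienoate (both C9 epimers) | CCC(O)C[C@@H](O[Si](C)(C)C(C)(C)C)[C@@H](C)/C=C/C=C(\C)C(=O)OCC
F2 | step 14 | ethyl (2E,4E,6S,7R)-7-[(tert-butyldimethylsilyl)oxy]-2,6-dimethyl-9-oxoundeca-2,4-dienoate | CCC(=O)C[C@@H](O[Si](C)(C)C(C)(C)C)[C@@H](C)/C=C/C=C(\C)C(=O)OCC
F3 | step 9 | ethyl (2E)-2-methylpenta-2,4-dienoate | C=C/C=C(\C)C(=O)OCC
F4 | step 15 | ethyl (2E,4E,6S,7R,9S,10S,11R,12E,14E,16E)-11-(acetyloxy)-7-[(tert-butyldimethylsilyl)oxy]-9-hydroxy-2,6,10,12,16-pentamethyl-17-(2-methyl-1,3-oxazol-4-yl)heptadeca-2,4,12,14,16-pentaenoate | CC(/C=C/C=C(\C)[C@H](OC(C)=O)[C@@H](C)[C@@H](O)C[C@@H](O[Si](C)(C)C(C)(C)C)[C@@H](C)/C=C/C=C(\C)C(=O)OCC)=C\c1coc(C)n1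
F5 | step 15 | ethyl (2E,4E,6S,7R,9S,10S,11R,12E,14E,16E)-11-(acetyloxy)-7,9-dihydroxy-2,6,10,12,16-pentamethyl-17-(2-methyl-1,3-oxazol-4-yl)heptadeca-2,4,12,14,16-pentaenoate | CC(/C=C/C=C(\C)[C@H](OC(C)=O)[C@@H](C)[C@@H](O)C[C@@H](O)[C@@H](C)/C=C/C=C(\C)C(=O)OCC)=C\c1coc(C)n1
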